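Ring C, the only ring built, is cut at C3–C4 and O1–C2. C4 is the carbonyl carbon of a ring A salicyloyl chloride and C3 is the α-carbon of a ring B α-benzyloxy ketone; the C–C bond is made first, the C–O bond second.
The route rests on one feature: ring A has adjacent oxygens on C8 and C8a, but only the C8a oxygen is ortho to the acyl carbon C4. Both can sit under one diphenylmethylene ketal; on acid unmasking O8a closes ring C and O8 is left as the lone free hydroxyl, while O5 stays benzylated so the 5,6,7-isomer cannot form.
The target then follows by acetylation of O8 and hydrogenolysis of the four benzyl ethers.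
The acid chloride comes from 2,3-dihydroxy-4-methoxybenzaldehyde by ketalisation, directed ortho-lithiation/hydroxylation next to the formyl group, benzylation, Pinnick oxidation and chlorination. The cyclic ketal is preferred to methoxymethyl ethers, which ortho to a carboxyl group are at risk of HCl cleavage and closure to a 1,3-benzodioxin-4-one during chloride formation. The ketone comes from a Weinreb ketone synthesis, which avoids alkoxide displacement on a phenacyl halide.

Key step: step 8

Assumption: benzyloxyacetyl chloride and 4-bromo-1,2-bis(benzyloxy)benzene are taken as purchasable; the target is achiral, so no stereocentre has to be set.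

Step 1
Reactants: 1 2,3-dihydroxy-4-methoxybenzaldehyde
Product: 2 7-methoxy-2,2-diphenyl-1,3-benzodioxole-4-carbaldehyde
Conditions: Ph2CCl2, Ph2O, 175 °C
Reagents that add atoms: dichlorodiphenylmethane, ClC(Cl)(c1ccccc1)c1ccccc1
Why: Ketalisation of a catechol with a gem-dichloride (two successive O-alkylations through the chlorodiphenylmethyl cation, HCl escaping at the reaction temperature) ties both catechol oxygens into one five-membered ketal that resists bases and organolithiums and that hot aqueous acid can later open.

Step 2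
Reactants: 2 7-methoxy-2,2-diphenyl-1,3-benzodioxole-4-carbaldehyde
Product: 6 5-hydroxy-7-methoxy-2,2-diphenyl-1,3-benzodioxole-4-carbaldehyde, via lithium α-amino alkoxide 3 (not isolated), via ortho-lithiated amino alkoxide 4 (not isolated), via aryltrimethoxyborate 5 (not isolated)
Conditions: Me2NCH2CH2NHMe, n-BuLi, THF, −20 °C; n-BuLi (3 equiv), −20 °C; B(OMe)3, −78 °C → 0 °C; AcOH, 30% H2O2, 0 °C
Reagents that add atoms: hydrogen peroxide, OO
Why: Directed ortho-metalation of an in situ lithium α-amino alkoxide: the amide adduct 3 shields the formyl carbon from n-BuLi and its chelating diamine arm should steer lithiation to C5 (benzodioxole numbering, ortho to the masked formyl) and not to C6 next to the methoxy group, after which borate trapping and buffered peroxide oxidation (aryl shift from boron to oxygen, much faster than Dakin oxidation of the released aldehyde in cold, weakly acidic medium) should give the phenol.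

Step 3
Reactants: 6 5-hydroxy-7-methoxy-2,2-diphenyl-1,3-benzodioxole-4-carbaldehyde
Product: 7 5-(benzyloxy)-7-methoxy-2,2-diphenyl-1,3-benzodioxole-4-carbaldehyde
Conditions: BnBr, K2CO3, DMF, 60 °C
Reagents that add atoms: benzyl bromide, BrCc1ccccc1
Why: Williamson ether synthesis, in which the phenoxide (although hydrogen-bonded to the formyl group) is alkylated by benzyl bromide in DMF and the future 5-oxygen is fixed as a benzyl ether.

Step 4
Reactants: 7 5-(benzyloxy)-7-methoxy-2,2-diphenyl-1,3-benzodioxole-4-carbaldehyde
Product: 8 5-(benzyloxy)-7-methoxy-2,2-diphenyl-1,3-benzodioxole-4-carboxylic acid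
Conditions: NaClO2, NaH2PO4, 2-methyl-2-butene, t-BuOH/THF/H2O, rt
Reagents that add atoms: sodium chlorite, [Na+].[O-]Cl=O
Why: Pinnick oxidation (chlorous acid adds to the aldehyde and fragments to the acid), with 2-methyl-2-butene trapping hypochlorous acid so that the electron-rich ring is not chlorinated and with a buffered medium that leaves the ketal and the benzyl ether intact.

Step 5
Reactants: 8 5-(benzyloxy)-7-methoxy-2,2-diphenyl-1,3-benzodioxole-4-carboxylic acid
Product: 9 5-(benzyloxy)-7-methoxy-2,2-diphenyl-1,3-benzodioxole-4-carbonyl chloride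
Conditions: (COCl)2, cat. DMF, CH2Cl2, 0 °C → rt; used crude
Reagents that add atoms: oxalyl chloride, O=C(Cl)C(=O)Cl
Why: Acid chloride formation through the Vilsmeier-type chloroiminium salt proceeds at room temperature, and the cyclic diphenylmethylene ketal offers no pendant acetal oxygen for attack on the acyl chloride and tolerates the anhydrous HCl released.

Step 6
Reactants: 10 benzyloxyacetyl chloride
Product: 11 2-(benzyloxy)-N-methoxy-N-methylacetamide
Conditions: MeNHOMe·HCl, K2CO3, CH2Cl2/H2O, 0 °C → rt
Reagents that add atoms: N,O-dimethylhydroxylamine hydrochloride, CNOC.Cl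
Why: Schotten–Baumann acylation of N,O-dimethylhydroxylamine by the acid chloride in a two-phase carbonate system is fast and should give the Weinreb amide without touching the benzyl ether.

Step 7
Reactants: 12 4-bromo-1,2-bis(benzyloxy)benzene; 11 2-(benzyloxy)-N-methoxy-N-methylacetamide
Product: 15 2-(benzyloxy)-1-[3,4-bis(benzyloxy)phenyl]ethanone, via 3,4-bis(benzyloxy)phenyllithium 13 (not isolated), via lithium hemiaminal alkoxide 14 (not isolated)
Conditions: n-BuLi, THF, −78 °C; 11, −78 → 0 °C; 1 M HCl
Reagents that add atoms: none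
Why: Bromine–lithium exchange followed by Weinreb ketone synthesis, in which the aryllithium adds once to the amide and the chelated tetrahedral adduct 14 holds until the acidic work-up, so that neither over-addition nor the epoxide and Favorskii pathways of an alkoxide displacement on a phenacyl halide can intervene.

Step 8
Reactants: 15 2-(benzyloxy)-1-[3,4-bis(benzyloxy)phenyl]ethanone; 9 5-(benzyloxy)-7-methoxy-2,2-diphenyl-1,3-benzodioxole-4-carbonyl chloride
Product: 20 3,5-bis(benzyloxy)-2-[3,4-bis(benzyloxy)phenyl]-8-hydroxy-7-methoxy-4H-chromen-4-one, via lithium enolate 16 (not isolated), via 1,3-diketone 17 (not isolated), via catechol diketone 18 (not isolated), via cyclic hemiketal 19 (not isolated)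
Conditions: LiN(SiMe3)2 (2.2 equiv), THF, −78 °C; 9, −78 °C → rt; AcOH, concentrate; AcOH/H2O (4:1), 110 °C
Reagents that add atoms: none
Why: LiN(SiMe3)2 converts 15 into the Z lithium enolate 16, in which lithium is chelated between the enolate oxygen and the benzyloxy oxygen, and this attacks acyl chloride 9 through carbon (Claisen-type acylation, addition–elimination at the acyl carbon) to form C3–C4, the second equivalent of base storing the product as the lithium diketonate of 17 so that it is not acylated again. Hot aqueous acetic acid then hydrolyses the diphenylmethylene ketal to catechol 18, whose hydroxyl ortho to the acyl carbon (the future O1 on C8a) adds to the ring B carbonyl in a 6-exo-trig closure to hemiketal 19, and acid-catalysed loss of water gives the 4-pyranone, so that O1–C2 is formed and ring C is closed. The closest known reaction type is the flavone synthesis in which a ketone lithium enolate is acylated by an O-protected salicyloyl chloride and the resulting 1,3-diketone is cyclodehydrated with acid. No stereocentre is set, since the sp3 centres of 17 to 19 become sp2 in 20. The step needs C- over O-acylation, which the tightly chelated lithium enolate in THF at low temperature should secure, and closure through one oxygen only, which the substrate secures because the C8 oxygen is meta to the acyl carbon and cannot reach it while the other ortho oxygen (O5) stays a benzyl ether. Aqueous acetic acid is chosen as the acid because it opens diphenylmethylene ketals of catechols while aryl benzyl ethers are normally retained.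

Step 9
Reactants: 20 3,5-bis(benzyloxy)-2-[3,4-bis(benzyloxy)phenyl]-8-hydroxy-7-methoxy-4H-chromen-4-one
Product: 21 3,5-bis(benzyloxy)-2-[3,4-bis(benzyloxy)phenyl]-7-methoxy-4-oxo-4H-chromen-8-yl acetate
Conditions: Ac2O, pyridine, cat. DMAP, CH2Cl2, 0 °C → rt
Reagents that add atoms: acetic anhydride, CC(=O)OC(C)=O
Why: Nucleophile-catalysed O-acylation of a phenol, in which O8 is the only hydroxyl of 20, so that no selectivity question arises.

Step 10
Reactants: 21 3,5-bis(benzyloxy)-2-[3,4-bis(benzyloxy)phenyl]-7-methoxy-4-oxo-4H-chromen-8-yl acetate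
Product: 22 2-(3,4-dihydroxyphenyl)-3,5-dihydroxy-7-methoxy-4-oxo-4H-chromen-8-yl acetate (gossypetin 7-methyl ether 8-acetate)
Conditions: H2 (1 atm), 10% Pd/C, EtOAc/THF, rt
Reagents that add atoms: none
Why: Catalytic hydrogenolysis of aryl benzyl ethers over palladium on carbon cleaves all four O–CH2Ph bonds under neutral conditions, and a non-hydroxylic solvent should keep the aryl acetate, which has no neighbouring free hydroxyl (O7 is methylated), from solvolysis or migration.

Compound list
1 | 2,3-dihydroxy-4-methoxybenzaldehyde | COc1ccc(C=O)c(O)c1O | starting material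
2 | 7-methoxy-2,2-diphenyl-1,3-benzodioxole-4-carbaldehyde | COc1ccc(C=O)c2OC(c3ccccc3)(c3ccccc3)Oc12 | intermediate
3 | lithium {[2-(dimethylamino)ethyl](methyl)amino}(7-methoxy-2,2-diphenyl-1,3-benzodioxol-4-yl)methanolate (racemic, formed in the flask) | [Li+].[O-]C(N(C)CCN(C)C)c1ccc(OC)c2OC(c3ccccc3)(c3ccccc3)Oc12 | intermediate
4 | lithium {[2-(dimethylamino)ethyl](methyl)amino}(5-lithio-7-methoxy-2,2-diphenyl-1,3-benzodioxol-4-yl)methanolate (racemic, formed in the flask) | [Li+].[O-]C(N(C)CCN(C)C)c1c([Li])cc(OC)c2OC(c3ccccc3)(c3ccccc3)Oc12 | intermediate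
5 | dilithium [4-({[2-(dimethylamino)ethyl](methyl)amino}(oxido)methyl)-7-methoxy-2,2-diphenyl-1,3-benzodioxol-5-yl]trimethoxyborate (racemic, formed in the flask) | [Li+].[Li+].[O-]C(N(C)CCN(C)C)c1c([B-](OC)(OC)OC)cc(OC)c2OC(c3ccccc3)(c3ccccc3)Oc12 | intermediate
6 | 5-hydroxy-7-methoxy-2,2-diphenyl-1,3-benzodioxole-4-carbaldehyde | COc1cc(O)c(C=O)c2OC(c3ccccc3)(c3ccccc3)Oc12 | intermediate
7 | 5-(benzyloxy)-7-methoxy-2,2-diphenyl-1,3-benzodioxole-4-carbaldehyde | COc1cc(OCc3ccccc3)c(C=O)c2OC(c3ccccc3)(c3ccccc3)Oc12 | intermediate
8 | 5-(benzyloxy)-7-methoxy-2,2-diphenyl-1,3-benzodioxole-4-carboxylic acid | COc1cc(OCc3ccccc3)c(C(=O)O)c2OC(c3ccccc3)(c3ccccc3)Oc12 | intermediate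
9 | 5-(benzyloxy)-7-methoxy-2,2-diphenyl-1,3-benzodioxole-4-carbonyl chloride | COc1cc(OCc3ccccc3)c(C(=O)Cl)c2OC(c3ccccc3)(c3ccccc3)Oc12 | intermediate
10 | benzyloxyacetyl chloride | O=C(Cl)COCc1ccccc1 | starting material
11 | 2-(benzyloxy)-N-methoxy-N-methylacetamide | CON(C)C(=O)COCc1ccccc1 | intermediate
12 | 4-bromo-1,2-bis(benzyloxy)benzene | Brc1ccc(OCc2ccccc2)c(OCc2ccccc2)c1 | starting material
13 | 3,4-bis(benzyloxy)phenyllithium (formed in the flask) | [Li]c1ccc(OCc2ccccc2)c(OCc2ccccc2)c1 | intermediate
14 | lithium 2-(benzyloxy)-1-[3,4-bis(benzyloxy)phenyl]-1-[methoxy(methyl)amino]ethanolate (racemic, formed in the flask) | [Li+].[O-]C(COCc1ccccc1)(N(C)OC)c1ccc(OCc2ccccc2)c(OCc2ccccc2)c1 | intermediate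
15 | 2-(benzyloxy)-1-[3,4-bis(benzyloxy)phenyl]ethanone | O=C(COCc1ccccc1)c1ccc(OCc2ccccc2)c(OCc2ccccc2)c1 | intermediate
16 | lithium (Z)-2-(benzyloxy)-1-[3,4-bis(benzyloxy)phenyl]ethenolate (formed in the flask) | [Li+].[O-]/C(=C\OCc1ccccc1)c1ccc(OCc2ccccc2)c(OCc2ccccc2)c1 | intermediate
17 | 2-(benzyloxy)-1-[5-(benzyloxy)-7-methoxy-2,2-diphenyl-1,3-benzodioxol-4-yl]-3-[3,4-bis(benzyloxy)phenyl]propane-1,3-dione (racemic; formed as its lithium enolate and set free by acetic acid) | COc1cc(OCc3ccccc3)c(C(=O)C(OCc3ccccc3)C(=O)c3ccc(OCc4ccccc4)c(OCc4ccccc4)c3)c2OC(c3ccccc3)(c3ccccc3)Oc12 | intermediate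
18 | 2-(benzyloxy)-1-[6-(benzyloxy)-2,3-dihydroxy-4-methoxyphenyl]-3-[3,4-bis(benzyloxy)phenyl]propane-1,3-dione (racemic, formed in the flask) | COc1cc(OCc2ccccc2)c(C(=O)C(OCc2ccccc2)C(=O)c2ccc(OCc3ccccc3)c(OCc3ccccc3)c2)c(O)c1O | intermediate
19 | 3,5-bis(benzyloxy)-2-[3,4-bis(benzyloxy)phenyl]-2,8-dihydroxy-7-methoxy-2,3-dihydro-4H-chromen-4-one (mixture of diastereomers, formed in the flask) | COc1cc(OCc2ccccc2)c2C(=O)C(OCc3ccccc3)C(O)(c3ccc(OCc4ccccc4)c(OCc4ccccc4)c3)Oc2c1O | intermediate
20 | 3,5-bis(benzyloxy)-2-[3,4-bis(benzyloxy)phenyl]-8-hydroxy-7-methoxy-4H-chromen-4-one | COc1cc(OCc2ccccc2)c2c(=O)c(OCc3ccccc3)c(-c3ccc(OCc4ccccc4)c(OCc4ccccc4)c3)oc2c1O | intermediate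
21 | 3,5-bis(benzyloxy)-2-[3,4-bis(benzyloxy)phenyl]-7-methoxy-4-oxo-4H-chromen-8-yl acetate | COc1cc(OCc2ccccc2)c2c(=O)c(OCc3ccccc3)c(-c3ccc(OCc4ccccc4)c(OCc4ccccc4)c3)oc2c1OC(C)=O | intermediate
22 | 2-(3,4-dihydroxyphenyl)-3,5-dihydroxy-7-methoxy-4-oxo-4H-chromen-8-yl acetate (gossypetin 7-methyl ether 8-acetate) | COc1cc(O)c2c(=O)c(O)c(-c3ccc(O)c(O)c3)oc2c1OC(C)=O | target

Total step count: 10. Longest linear sequence: 8 steps (steps 1 to 5, then 8, 9 and 10); steps 6 and 7 form the side branch to the ketone.

Steps most likely to fail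

Step 8. The enolate may be acylated on oxygen or may react only slowly with the doubly ortho-substituted acyl chloride. In the acid stage the ketal may open incompletely, or the peri benzyl ether on O5 may be lost in hot acid. The fallback forms the same C3–C4 bond by aldol addition and oxidation instead of acylation. It sets out from aldehyde 7 and ketone 15, so steps 4 and 5 are not needed. Enolate 16 (LiN(SiMe3)2, THF, −78 °C) would add to 7 to give the aldol adduct 2-(benzyloxy)-3-[5-(benzyloxy)-7-methoxy-2,2-diphenyl-1,3-benzodioxol-4-yl]-1-[3,4-bis(benzyloxy)phenyl]-3-hydroxypropan-1-one F1 as a mixture of diastereomers. Oxidation of this β-hydroxy ketone with Dess–Martin periodinane in CH2Cl2 should give diketone 17, where the fallback comes back to the route; the aqueous acetic acid stage then leads to 20 as before.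

Step 2. Metalation may be incomplete or may go next to the methoxy group, and the released aldehyde may be over-oxidised by peroxide in a Dakin-type reaction. The fallback sets out from aldehyde 2, moves the oxidation of the formyl group ahead of the metalation and uses the carboxylate as directing group, so that no aldehyde is present when peroxide is added. Pinnick oxidation of 2 would give 7-methoxy-2,2-diphenyl-1,3-benzodioxole-4-carboxylic acid F2. Carboxylate-directed ortho-lithiation (s-BuLi, TMEDA, THF, −78 °C), trapping with B(OMe)3 and oxidation with H2O2/AcOH should give 5-hydroxy-7-methoxy-2,2-diphenyl-1,3-benzodioxole-4-carboxylic acid F3. Double benzylation (BnBr, K2CO3, DMF) would give benzyl 5-(benzyloxy)-7-methoxy-2,2-diphenyl-1,3-benzodioxole-4-carboxylate F4, and saponification (KOH, EtOH/THF/H2O, reflux) would return acid 8, where the fallback comes back to the route.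

Step 10. The aryl acetate may be partly lost by solvolysis or acyl transfer, the debenzylation may stall at the chelated ether on O5, or the C2–C3 double bond may be saturated on long exposure. The fallback replaces hydrogenolysis by Lewis-acid ether cleavage. It sets out from 21 and treats it with BCl3 and pentamethylbenzene in CH2Cl2 at −78 °C; the benzyl cations are trapped by the arene, and the acetate and the aryl methyl ether are expected to survive at this temperature. After aqueous work-up it comes back at target 22 and makes no new compound (F0).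

Further compounds
F1 | step 8 | 2-(benzyloxy)-3-[5-(benzyloxy)-7-methoxy-2,2-diphenyl-1,3-benzodioxol-4-yl]-1-[3,4-bis(benzyloxy)phenyl]-3-hydroxypropan-1-one (mixture of diastereomers) | COc1cc(OCc3ccccc3)c(C(O)C(OCc3ccccc3)C(=O)c3ccc(OCc4ccccc4)c(OCc4ccccc4)c3)c2OC(c3ccccc3)(c3ccccc3)Oc12
F2 | step 2 | 7-methoxy-2,2-diphenyl-1,3-benzodioxole-4-carboxylic acid | COc1ccc(C(=O)O)c2OC(c3ccccc3)(c3ccccc3)Oc12
F3 | step 2 | 5-hydroxy-7-methoxy-2,2-diphenyl-1,3-benzodioxole-4-carboxylic acid | COc1cc(O)c(C(=O)O)c2OC(c3ccccc3)(c3ccccc3)Oc12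
F4 | step 2 | benzyl 5-(benzyloxy)-7-methoxy-2,2-diphenyl-1,3-benzodioxole-4-carboxylate | COc1cc(OCc3ccccc3)c(C(=O)OCc3ccccc3)c2OC(c3ccccc3)(c3ccccc3)Oc12
F0 | step 10 | none | none
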